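We decide to read these flasks by counting half-lives, because a count tells us which step is over and which still runs.

| flask | substrate | partner | remark | time |
|---|---|---|---|---|
| ash | 0.27 M | 1 equiv | run made earlier |  |
| south | 0.080 M | 1.00 equiv |  | 3.0 d |
| south-east | 0.12 M | 1.00 equiv |  | 3.0 d |
| north-east | 0.20 M | 1.00 equiv |  | 3.0 d |

ash run (percent of the substrate charged)

| time / h | open intermediate / % | target / % |
|---|---|---|
| 3.00 | 14 | 2 |
| 6.00 | 16 | 1 |
| 15.0 | 21 | 8 |
| 40.0 | 15 | 15 |

(scatter of a reading: 1.5 percentage points)

- "hardly changes" means that all values lie within two and a half points (for a concentration: within two and a half percent of the largest)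

- [open intermediate] at the end for south, south-east, north-east, in this order
- the course of these numbers from the first flask to the last (rises all the way / falls, then rises / hardly changes / falls all the way / rises, then falls)

At the bench we call a step over after 5 half-lives. In the ash run, the open intermediate reaches 14% after 3.00 h, against its highest reading of 21%. Taken as a first-order approach, this reads as a settling half-life of 1.89 h. The asked 3.0 d is far longer than that, since it holds 38.0 settling half-lives.

Substrate was not read, so we take it as what is neither open intermediate nor target in the ash run at 15.0 h. The ratio then reads 0.296. We call it the balance ratio: [open intermediate] over [substrate] once the fast step has settled, a pre-equilibrium.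

The rule gives a ratio, but it gives no amount. Between 15.0 h and 40.0 h the ash reading falls to 15%, a drain half-life of 51.5 h. This is much slower than settling, so the ratio can hold while the pair drains. But 3.0 d is 1.40 of these ash drain half-lives, fewer than the rule's 5, so by the rule the drain is not over.

Our own reckoning assumes the ash pace in every flask, which gives an estimate of 9.75% of each charge as open intermediate. North-east then stands at 2.50 times south. The forecast differs, with a factor of 4.31: “Being second-order in formation, [I] rises steadily with concentration”. Both expect the course "rises all the way".

| Flask | Charge | Our reckoning | Forecast |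
|---|---|---|---|
| south | 0.080 M | 0.00780 M | 0.0052 M |
| south-east | 0.12 M | 0.0117 M | 0.0102 M |
| north-east | 0.20 M | 0.0195 M | 0.0224 M |

The flasks give 0.0156 M, 0.0214 M and 0.0309 M, so the course is "rises all the way", and north-east stands at 1.98 times south.

    substrate ⇌ open intermediate (K = 0.320, k = 0.0700 h⁻¹)
    partner → second intermediate (k = 0.750 h⁻¹)
    open intermediate + second intermediate → target (k = 0.190 M⁻¹ h⁻¹)
    2 open intermediate → homo product (k = 0.150 M⁻¹ h⁻¹)
    partner ⇌ dormant form (K = 2.00, k = 0.0200 h⁻¹)
    partner + target → over-reaction product (k = 0.250 M⁻¹ h⁻¹)
    partner → decomposed reagent (k = 0.750 h⁻¹)

In south, substrate and open intermediate relax by this step alone, both ways together, with a half-life of 0.100 d, short against 3.0 d. South has 63.3% of its substrate left at 3.00 d, and the balance ratio turns that into 0.0150 M of open intermediate. North-east has 51.8% left at 3.00 d, which the same ratio turns into 0.0307 M, and the flask holds 0.0309 M.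

The runs are simulated on assumed constants.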